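Ring B is closed last, at C6–C7, by a 6-endo vinyl-radical cyclisation. The precursor is a monocyclic ring-A cyclohexane: the quaternary C10 carries an α-methyl-β-iodo enone chain (C9, C8, C7) and C5 an exocyclic methylene (C6). The step exploits two features of the target: the C7=C8 trisubstituted alkene of ring B, carried as the vinyl iodide so that the double bond lands regiospecifically, and C5, which, flanked by the quaternary C4 and C10, forces the radical onto C6 and then takes up hydrogen trans to the C10 methyl. One operation thus gives ring B, the C6–C7 bond, the C7=C8 alkene and the trans ring fusion.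

Key step: step 8

Numbering: locants C1–C12 in names and explanations are drimane numbers of the target (ring A: C1–C5 and C10; ring B: C5–C10; C11 is the CH2O carbon, C12 the methyl on C8).

Assumption: the bifunctional catalyst of step 1 is taken to deliver the (S)-configured adduct 3; should its sense of induction be opposite, the pseudo-enantiomeric catalyst of the quinidine series is used.

Step 1
Reactants: 1 2-methyl-3-oxobutanenitrile; 2 pent-1-en-3-one (ethyl vinyl ketone)
Product: 3 (2S)-2-acetyl-2-methyl-5-oxoheptanenitrile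
Conditions: quinine-derived thiourea catalyst 1-[3,5-bis(trifluoromethyl)phenyl]-3-(6'-methoxycinchonan-9-yl)thiourea (10 mol%), toluene, −20 °C
Reagents that add atoms: none
Why: Organocatalytic asymmetric Michael addition, in which the quinuclidine base forms the stabilised cyano-ketone enolate and the thiourea hydrogen-bonds the vinyl ketone, so that one enolate face reacts and the C10 quaternary stereocentre is set.

Step 2
Reactants: 3 (2S)-2-acetyl-2-methyl-5-oxoheptanenitrile
Product: 4 (1R)-1,2,3-trimethyl-4-oxocyclohex-2-ene-1-carbonitrile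
Conditions: p-TsOH·H2O (0.1 equiv), toluene, reflux, Dean–Stark
Reagents that add atoms: none
Why: Acid-catalysed intramolecular aldol condensation (ring-forming half of a Robinson annulation), in which the enol of the ethyl ketone attacks the acetyl carbonyl and water is lost; the non-enolisable quaternary centre is retained and acid avoids retro-Michael cleavage.

Step 3
Reactants: 4 (1R)-1,2,3-trimethyl-4-oxocyclohex-2-ene-1-carbonitrile
Product: 5 (1R)-1,3,3-trimethyl-2-methylidene-4-oxocyclohexane-1-carbonitrile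
Conditions: KOtBu (1.2 equiv), t-BuOH/THF, 0 °C; then MeI (1.5 equiv), 0 °C → rt
Reagents that add atoms: iodomethane, CI
Why: Deconjugative α-alkylation of the enone, in which γ-deprotonation at C6 (the only γ-hydrogens, C10 being quaternary) gives the extended dienolate that is methylated at C4, creating the gem-dimethyl carbon and leaving the double bond as the exocyclic C5=C6 methylene; no stereocentre is formed.

Step 4
Reactants: 5 (1R)-1,3,3-trimethyl-2-methylidene-4-oxocyclohexane-1-carbonitrile
Product: 6 (1R)-1,5,5-trimethyl-6-methylidene-4-[(triisopropylsilyl)oxy]cyclohex-3-ene-1-carbonitrile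
Conditions: TIPSOTf (1.3 equiv), Et3N (2 equiv), CH2Cl2, 0 °C → rt
Reagents that add atoms: triisopropylsilyl trifluoromethanesulfonate, CC(C)[Si](C(C)C)(C(C)C)OS(=O)(=O)C(F)(F)F
Why: Silyl enol ether formation by soft enolisation; C2 is the only enolisable position, so the C2=C3 enol ether forms regiospecifically, masks the C3 ketone and later serves as the handle for oxidation at C2.

Step 5
Reactants: 6 (1R)-1,5,5-trimethyl-6-methylidene-4-[(triisopropylsilyl)oxy]cyclohex-3-ene-1-carbonitrile
Product: 8 1-[(1R)-1,5,5-trimethyl-6-methylidene-4-[(triisopropylsilyl)oxy]cyclohex-3-en-1-yl]propan-1-one, via ketimine 7 (not isolated)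
Conditions: EtMgBr (2 equiv), CuBr·SMe2 (5 mol%), THF, 60 °C; then AcOH/NaOAc buffer (pH 4.5), THF/H2O, rt
Reagents that add atoms: ethylmagnesium bromide, CC[Mg]Br; water, O
Why: Grignard addition to the hindered nitrile stops at the magnesium ketimine, which is hydrolysed to the C9 ketone at the pH where imine hydrolysis is fast and the triisopropylsilyl enol ether should survive.

Step 6
Reactants: 8 1-[(1R)-1,5,5-trimethyl-6-methylidene-4-[(triisopropylsilyl)oxy]cyclohex-3-en-1-yl]propan-1-one
Product: 9 (2Z)-3-hydroxy-2-methyl-1-[(1R)-1,5,5-trimethyl-6-methylidene-4-[(triisopropylsilyl)oxy]cyclohex-3-en-1-yl]prop-2-en-1-one (enol form of the α-formyl ketone)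
Conditions: LDA (1.1 equiv), THF, −78 °C; HCO2CH2CF3 (1.5 equiv), −78 °C; aq. NH4Cl
Reagents that add atoms: 2,2,2-trifluoroethyl formate, O=COCC(F)(F)F
Why: Claisen-type C-formylation of the lithium enolate (C8 is the only enolisable carbon of the C9 ketone) with an activated formate introduces C7; the product rests as the hydrogen-bonded enol.

Step 7
Reactants: 9 (2Z)-3-hydroxy-2-methyl-1-[(1R)-1,5,5-trimethyl-6-methylidene-4-[(triisopropylsilyl)oxy]cyclohex-3-en-1-yl]prop-2-en-1-one
Product: 10 (2E)-3-iodo-2-methyl-1-[(1R)-1,5,5-trimethyl-6-methylidene-4-[(triisopropylsilyl)oxy]cyclohex-3-en-1-yl]prop-2-en-1-one (the Z isomer, if formed, serves equally)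
Conditions: PPh3 (1.3 equiv), I2 (1.3 equiv), Et3N (1.5 equiv), MeCN/CH2Cl2, 0 °C → rt
Reagents that add atoms: iodine, I-I
Why: Conversion of a vinylogous acid into a β-iodo enone, in which the enol oxygen is activated as an oxyphosphonium ion and replaced by iodide through addition–elimination at C7, driven by formation of Ph3P=O.

Step 8
Reactants: 10 (2E)-3-iodo-2-methyl-1-[(1R)-1,5,5-trimethyl-6-methylidene-4-[(triisopropylsilyl)oxy]cyclohex-3-en-1-yl]prop-2-en-1-one
Product: 11 (5R,10R)-3-[(triisopropylsilyl)oxy]-11-nordrima-2,7-dien-9-one, i.e. (4aR,8aR)-2,5,5,8a-tetramethyl-6-[(triisopropylsilyl)oxy]-4a,5,8,8a-tetrahydronaphthalen-1(4H)-one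
Conditions: Bu3SnH (1.3 equiv, added over 6 h), AIBN (0.2 equiv), benzene (0.005 M), 80 °C
Reagents that add atoms: none
Why: Bu3Sn• abstracts iodine from 10 to give the σ-vinyl radical at C7, which inverts freely (the alkene geometry of 10 is therefore of no consequence), adds to the terminal carbon C6 of the C5=C6 exocyclic alkene and leaves a tertiary radical at C5 that is reduced by Bu3SnH. The closest known reaction type is the tin-hydride cyclisation of vinyl radicals from vinyl halides onto alkenes. Ring B is closed in the 6-endo-trig mode, with the C7=C8 double bond staying exactly where the vinyl iodide placed it. The new stereocentre C5 is set in the hydrogen-atom transfer: the face of the C5 radical syn to the axial methyl groups on C4 and C10 is shielded, so hydrogen should enter anti to the C10 methyl and give the trans ring fusion. The step needs 6-endo over 5-exo attack and cyclisation faster than reduction or 1,5-hydrogen transfer: the first is secured by C5 being fully substituted between the quaternary C4 and C10 (a 5-exo adduct would in any case ring-expand by 3-exo attack on the enone and Dowd–Beckwith-type fragmentation to the same C5 radical), the second by the polarity match of the electrophilic β-acylvinyl radical with the electron-rich 1,1-disubstituted alkene and by slow addition of Bu3SnH at high dilution.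

Step 9
Reactants: 11 (5R,10R)-3-[(triisopropylsilyl)oxy]-11-nordrima-2,7-dien-9-one
Product: 12 (5S,10R)-3-[(triisopropylsilyl)oxy]drima-2,7,9(11)-triene
Conditions: Ph3PCH3Br (4 equiv), KOtBu (3.8 equiv), toluene, rt → 90 °C
Reagents that add atoms: methyltriphenylphosphonium bromide, C[P+](c1ccccc1)(c1ccccc1)c1ccccc1.[Br-]
Why: Wittig methylenation with salt-free Ph3P=CH2 at elevated temperature, as used for hindered ketones, converts the C9 carbonyl into the exocyclic C9=C11 alkene and so introduces C11.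

Step 10
Reactants: 12 (5S,10R)-3-[(triisopropylsilyl)oxy]drima-2,7,9(11)-triene
Product: 14 (5S,9R,10R)-3-[(triisopropylsilyl)oxy]drima-2,7-dien-11-ol, via alkylborane 13 (not isolated)
Conditions: 9-BBN (1.5 equiv), THF, 0 °C → rt; then NaOH (aq.), H2O2, 0 °C
Reagents that add atoms: hydrogen peroxide, OO
Why: Hydroboration–oxidation, in which the bulky borane reacts only at the unhindered terminal carbon C11 of the 1,1-disubstituted alkene and delivers hydrogen to C9 from the face anti to the axial C10 methyl, setting C9 (R) with the CH2OH group equatorial.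

Step 11
Reactants: 14 (5S,9R,10R)-3-[(triisopropylsilyl)oxy]drima-2,7-dien-11-ol; 15 7-hydroxy-2H-chromen-2-one (umbelliferone)
Product: 16 7-{[(5S,9R,10R)-3-[(triisopropylsilyl)oxy]drima-2,7-dien-11-yl]oxy}-2H-chromen-2-one
Conditions: PPh3 (1.5 equiv), DIAD (1.5 equiv), THF, 0 → 45 °C
Reagents that add atoms: none
Why: Mitsunobu etherification of the primary alcohol with the acidic phenol (pKa about 8) forms the C11–O aryl ether without touching a stereocentre.

Step 12
Reactants: 16 7-{[(5S,9R,10R)-3-[(triisopropylsilyl)oxy]drima-2,7-dien-11-yl]oxy}-2H-chromen-2-one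
Product: 18 7-{[(2S,5S,9R,10R)-2-hydroxy-3-oxodrim-7-en-11-yl]oxy}-2H-chromen-2-one, via silyloxy epoxide 17 (not isolated)
Conditions: DMDO (1.05 equiv, acetone solution), CH2Cl2, −78 → −40 °C; then TBAF (1.2 equiv), AcOH (1.5 equiv), THF, 0 °C
Reagents that add atoms: dimethyldioxirane, CC1(C)OO1
Why: Rubottom-type oxidation, in which dimethyldioxirane epoxidises the electron-rich enol ether (faster than the C7=C8 alkene or the coumarin) on the face anti to the axial methyl groups on C4 and C10 and fluoride then collapses the silyloxy epoxide to the ketone, setting the equatorial C2 hydroxyl (S).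

Step 13
Reactants: 18 7-{[(2S,5S,9R,10R)-2-hydroxy-3-oxodrim-7-en-11-yl]oxy}-2H-chromen-2-one
Product: 19 7-{[(2S,3S,5S,9R,10R)-2,3-dihydroxydrim-7-en-11-yl]oxy}-2H-chromen-2-one, i.e. 7-{[(1R,4aS,6S,7S,8aR)-6,7-dihydroxy-2,5,5,8a-tetramethyl-1,4,4a,5,6,7,8,8a-octahydronaphthalen-1-yl]methoxy}-2H-chromen-2-one (target)
Conditions: NaBH4 (1.5 equiv), MeOH/CH2Cl2, −20 °C
Reagents that add atoms: none
Why: Hydride reduction of the C3 ketone by axial attack anti to the axial C4 methyl should give the equatorial alcohol (S) and thus the trans-diequatorial 2,3-diol, as known for 2-hydroxy-3-oxo-4,4-dimethyl decalin systems.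

Compound list
1 | 2-methyl-3-oxobutanenitrile | CC(=O)C(C)C#N | starting material
2 | pent-1-en-3-one (ethyl vinyl ketone) | CCC(=O)C=C | starting material
3 | (2S)-2-acetyl-2-methyl-5-oxoheptanenitrile | CCC(=O)CC[C@@](C)(C#N)C(C)=O | intermediate
4 | (1R)-1,2,3-trimethyl-4-oxocyclohex-2-ene-1-carbonitrile | N#C[C@]1(C)CCC(=O)C(C)=C1C | intermediate
5 | (1R)-1,3,3-trimethyl-2-methylidene-4-oxocyclohexane-1-carbonitrile | N#C[C@]1(C)CCC(=O)C(C)(C)C1=C | intermediate
6 | (1R)-1,5,5-trimethyl-6-methylidene-4-[(triisopropylsilyl)oxy]cyclohex-3-ene-1-carbonitrile | N#C[C@]1(C)CC=C(O[Si](C(C)C)(C(C)C)C(C)C)C(C)(C)C1=C | intermediate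
7 | 1-[(1R)-1,5,5-trimethyl-6-methylidene-4-[(triisopropylsilyl)oxy]cyclohex-3-en-1-yl]propan-1-imine | CCC(=N)[C@]1(C)CC=C(O[Si](C(C)C)(C(C)C)C(C)C)C(C)(C)C1=C | intermediate (not isolated)
8 | 1-[(1R)-1,5,5-trimethyl-6-methylidene-4-[(triisopropylsilyl)oxy]cyclohex-3-en-1-yl]propan-1-one | CCC(=O)[C@]1(C)CC=C(O[Si](C(C)C)(C(C)C)C(C)C)C(C)(C)C1=C | intermediate
9 | (2Z)-3-hydroxy-2-methyl-1-[(1R)-1,5,5-trimethyl-6-methylidene-4-[(triisopropylsilyl)oxy]cyclohex-3-en-1-yl]prop-2-en-1-one | O/C=C(C)\C(=O)[C@]1(C)CC=C(O[Si](C(C)C)(C(C)C)C(C)C)C(C)(C)C1=C | intermediate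
10 | (2E)-3-iodo-2-methyl-1-[(1R)-1,5,5-trimethyl-6-methylidene-4-[(triisopropylsilyl)oxy]cyclohex-3-en-1-yl]prop-2-en-1-one | I/C=C(C)/C(=O)[C@]1(C)CC=C(O[Si](C(C)C)(C(C)C)C(C)C)C(C)(C)C1=C | intermediate
11 | (5R,10R)-3-[(triisopropylsilyl)oxy]-11-nordrima-2,7-dien-9-one | CC1=CC[C@@H]2C(C)(C)C(O[Si](C(C)C)(C(C)C)C(C)C)=CC[C@@]2(C)C1=O | intermediate
12 | (5S,10R)-3-[(triisopropylsilyl)oxy]drima-2,7,9(11)-triene | CC1=CC[C@@H]2C(C)(C)C(O[Si](C(C)C)(C(C)C)C(C)C)=CC[C@@]2(C)C1=C | intermediate
13 | 9-{(5S,9R)-3-[(triisopropylsilyl)oxy]drima-2,7-dien-11-yl}-9-borabicyclo[3.3.1]nonane (C11 alkylborane of 12, ring configuration as in 14) | CC1=CC[C@@H]2C(C)(C)C(O[Si](C(C)C)(C(C)C)C(C)C)=CC[C@@]2(C)[C@@H]1CB1C2CCCC1CCC2 | intermediate (not isolated)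
14 | (5S,9R,10R)-3-[(triisopropylsilyl)oxy]drima-2,7-dien-11-ol | CC1=CC[C@@H]2C(C)(C)C(O[Si](C(C)C)(C(C)C)C(C)C)=CC[C@@]2(C)[C@@H]1CO | intermediate
15 | 7-hydroxy-2H-chromen-2-one (umbelliferone) | O=c1ccc2ccc(O)cc2o1 | starting material
16 | 7-{[(5S,9R,10R)-3-[(triisopropylsilyl)oxy]drima-2,7-dien-11-yl]oxy}-2H-chromen-2-one | CC1=CC[C@@H]2C(C)(C)C(O[Si](C(C)C)(C(C)C)C(C)C)=CC[C@@]2(C)[C@@H]1COc1ccc2ccc(=O)oc2c1 | intermediate
17 | 7-{[(2S,3S,5S,9R,10R)-2,3-epoxy-3-[(triisopropylsilyl)oxy]drim-7-en-11-yl]oxy}-2H-chromen-2-one | CC1=CC[C@@H]2C(C)(C)[C@@]3(O[Si](C(C)C)(C(C)C)C(C)C)O[C@H]3C[C@@]2(C)[C@@H]1COc1ccc2ccc(=O)oc2c1 | intermediate (not isolated)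
18 | 7-{[(2S,5S,9R,10R)-2-hydroxy-3-oxodrim-7-en-11-yl]oxy}-2H-chromen-2-one | CC1=CC[C@@H]2C(C)(C)C(=O)[C@@H](O)C[C@@]2(C)[C@@H]1COc1ccc2ccc(=O)oc2c1 | intermediate
19 | 7-{[(2S,3S,5S,9R,10R)-2,3-dihydroxydrim-7-en-11-yl]oxy}-2H-chromen-2-one | CC1=CC[C@@H]2C(C)(C)[C@H](O)[C@@H](O)C[C@@]2(C)[C@@H]1COc1ccc2ccc(=O)oc2c1 | target

Total step count: 13. Longest linear sequence: 13 steps (1 → 19; compounds 2 and 15 enter as commercial partners).

Steps most likely to fail

Step 8. The vinyl radical may be reduced by the tin hydride, or may shift a hydrogen atom from the C10 methyl or from C1 (1,5-transfer), before it reaches C6. The fallback closes ring B at the same C6–C7 bond with an acyl radical and sets out from compound 6. DIBAL-H (toluene, −78 °C, mild aqueous work-up) should give the aldehyde (1R)-1,5,5-trimethyl-6-methylidene-4-[(triisopropylsilyl)oxy]cyclohex-3-ene-1-carbaldehyde F1. Still–Gennari olefination with methyl 2-[bis(2,2,2-trifluoroethoxy)phosphoryl]propanoate (KHMDS, 18-crown-6, THF, −78 °C) should give the enoate methyl (2Z)-2-methyl-3-[(1S)-1,5,5-trimethyl-6-methylidene-4-[(triisopropylsilyl)oxy]cyclohex-3-en-1-yl]prop-2-enoate F2, with the ester cis to C10. Me2AlSePh (CH2Cl2, 0 °C → rt) should convert it into the selenoester Se-phenyl (2Z)-2-methyl-3-[(1S)-1,5,5-trimethyl-6-methylidene-4-[(triisopropylsilyl)oxy]cyclohex-3-en-1-yl]prop-2-eneselenoate F3. Bu3SnH/AIBN (benzene, 80 °C, high dilution) generates the acyl radical at C7, which closes 6-endo onto C6 and, after hydrogen transfer to C5 anti to the C10 methyl, should give the enone (5S,10S)-3-[(triisopropylsilyl)oxy]-11-nordrima-2,8-dien-7-one F4. Luche reduction (NaBH4, CeCl3·7H2O, MeOH, −78 °C, axial hydride) should give the alcohol (5S,7R,10S)-3-[(triisopropylsilyl)oxy]-11-nordrima-2,8-dien-7-ol F5, with the C7 oxygen syn to the C10 methyl. KH and Bu3SnCH2I (THF, 0 °C) should give the ether (5S,7R,10S)-7-[(tributylstannyl)methoxy]-3-[(triisopropylsilyl)oxy]-11-nordrima-2,8-diene F6. Finally n-BuLi (THF, −78 °C) brings about tin–lithium exchange and [2,3]-Wittig–Still rearrangement, which moves the CH2O unit suprafacially from O7 to C9 and shifts the double bond to C7=C8; the route is rejoined at compound 14.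

Step 1. Facial discrimination may be weak for the small acyclic cyano ketone, so that the quaternary centre forms with insufficient enantiomeric purity. The fallback replaces the chiral catalyst by a stoichiometric chiral auxiliary and sets out from compound 1. Condensation with (1S)-1-phenylethanamine (p-TsOH cat., toluene, reflux, water removal) should give the secondary enaminonitrile 2-methyl-3-{[(1S)-1-phenylethyl]amino}but-2-enenitrile F7. Its conjugate addition to 2 (THF, 40 °C) passes through a compact aza-ene-like transition state in which N–H is transferred to the enone while the phenyl group shields one face, and should give the ketimine (2R)-2-methyl-5-oxo-2-{N-[(1S)-1-phenylethyl]ethanimidoyl}heptanenitrile F8. Hydrolysis with aqueous AcOH (THF, rt) liberates the auxiliary and returns the route at compound 3. The antipodal amine serves if the sense of induction demands it.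

Step 9. The ylide may act as a base on the γ-hydrogens at C6 (dienolate formation, possible deconjugation on work-up) in place of adding to the hindered C9 carbonyl. The fallback sets out from compound 11. MeLi with anhydrous CeCl3 (THF, −78 °C) adds a methyl group to C9 anti to the C10 methyl and should give the tertiary allylic alcohol (5R,9R,10R)-3-[(triisopropylsilyl)oxy]drima-2,7-dien-9-ol F9. Burgess reagent (benzene, 50 °C) then removes water by syn-elimination towards the new methyl group and returns the route at compound 12.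

Further compounds
F1 | step 8 | (1R)-1,5,5-trimethyl-6-methylidene-4-[(triisopropylsilyl)oxy]cyclohex-3-ene-1-carbaldehyde | O=C[C@]1(C)CC=C(O[Si](C(C)C)(C(C)C)C(C)C)C(C)(C)C1=C
F2 | step 8 | methyl (2Z)-2-methyl-3-[(1S)-1,5,5-trimethyl-6-methylidene-4-[(triisopropylsilyl)oxy]cyclohex-3-en-1-yl]prop-2-enoate | COC(=O)/C(C)=C\[C@]1(C)CC=C(O[Si](C(C)C)(C(C)C)C(C)C)C(C)(C)C1=C
F3 | step 8 | Se-phenyl (2Z)-2-methyl-3-[(1S)-1,5,5-trimethyl-6-methylidene-4-[(triisopropylsilyl)oxy]cyclohex-3-en-1-yl]prop-2-eneselenoate | O=C([Se]c1ccccc1)/C(C)=C\[C@]1(C)CC=C(O[Si](C(C)C)(C(C)C)C(C)C)C(C)(C)C1=C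
F4 | step 8 | (5S,10S)-3-[(triisopropylsilyl)oxy]-11-nordrima-2,8-dien-7-one | CC1=C[C@]2(C)CC=C(O[Si](C(C)C)(C(C)C)C(C)C)C(C)(C)[C@H]2CC1=O
F5 | step 8 | (5S,7R,10S)-3-[(triisopropylsilyl)oxy]-11-nordrima-2,8-dien-7-ol | CC1=C[C@]2(C)CC=C(O[Si](C(C)C)(C(C)C)C(C)C)C(C)(C)[C@H]2C[C@H]1O
F6 | step 8 | (5S,7R,10S)-7-[(tributylstannyl)methoxy]-3-[(triisopropylsilyl)oxy]-11-nordrima-2,8-diene | CC1=C[C@]2(C)CC=C(O[Si](C(C)C)(C(C)C)C(C)C)C(C)(C)[C@H]2C[C@H]1OC[Sn](CCCC)(CCCC)CCCC
F7 | step 1 | 2-methyl-3-{[(1S)-1-phenylethyl]amino}but-2-enenitrile (E/Z mixture) | CC(N[C@@H](C)c1ccccc1)=C(C)C#N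
F8 | step 1 | (2R)-2-methyl-5-oxo-2-{N-[(1S)-1-phenylethyl]ethanimidoyl}heptanenitrile | CCC(=O)CC[C@@](C)(C#N)C(C)=N[C@@H](C)c1ccccc1
F9 | step 9 | (5R,9R,10R)-3-[(triisopropylsilyl)oxy]drima-2,7-dien-9-ol | CC1=CC[C@@H]2C(C)(C)C(O[Si](C(C)C)(C(C)C)C(C)C)=CC[C@@]2(C)[C@]1(C)O
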